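**Plan**

Numbering is that of eremophilane (ring A: C1–C2–C3–C4–C5–C10; ring B: C5–C6–C7–C8–C9–C10; C11 on C7); β is the face of the C5 methyl group.
Retrosynthesis: the O3 ester bond is cut first (acid 26, itself cut at its C2=C3 alkene and at the angelate ester); the C8 ketone/C9 hydroxyl go back to a C8=C9 alkene and the isopropenyl group to a C11 carbinol; the C1–C10 bond of cis-octalone 14 is then cut while a C3–C8 bond is restored, giving bridged vinyl carbinol 10; last, the vinyl C2–C3 bond, the two C11–methyl bonds and the Diels–Alder bonds C5–C6 and C7–C8 are cut, down to 2,3-dimethylphenol and methyl acrylate.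
Feature used: the cis C5/C10 fusion, the C3 oxygen three bonds from C10 (C3–C2–C1–C10) and the C8/C9 oxygen pair of ring B are the footprint of the diene C1=C2–C3(O)–C8–C9=C10 held in a 2-vinylbicyclo[2.2.2]oct-5-en-2-ol with bridgeheads C5 and C8.
Forward: the bicycle (bridges C3–C4, C6–C7, C9=C10) is built first; the [3,3] shift closes ring A and releases ring B; ring B is oxidised (diol, isopropenyl), ring A is reduced at C3 and acylated with the side chain, and the C8 ketone is unveiled last.
Stereochemistry: C5, C7, C8 from the endo Diels–Alder adduct and its resolution; C10 from the shift; C4 by equilibration next to the C3 ketone; C3 by dissolving-metal reduction; C9 by hydroxyl-directed osmylation of the convex face; the side-chain centre from (R)-pent-4-en-2-ol, the Z-alkene from angelic acid, the E-alkene from cross-metathesis.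

Key step: step 7

Remark: dienone 2 is racemic by its origin, so the antipodes are parted at adduct 4; C4 of the bicyclic intermediates is only a relay centre and is set for good in step 7.

**Route**

Step 1
Reactants: 1 2,3-dimethylphenol
Product: 2 racemic acetoxy dienone
Conditions: Pb(OAc)4 (1.1 equiv), AcOH/CH2Cl2, 0 °C → rt
Reagents that add atoms: lead tetraacetate, CC(=O)O[Pb](OC(C)=O)(OC(C)=O)OC(C)=O
Why: Wessely acetoxylation, in which the aryloxy lead triacetate passes an acetoxy group to the ortho carbon, and only attack at the methyl-bearing C-2 (the later C4) gives a dienone that cannot tautomerise back to a phenol, while the methyl group on the diene terminus slows dimerisation enough for the crude dienone to be used at once.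

Step 2
Reactants: 2 racemic acetoxy dienone, 3 methyl acrylate
Product: 4 racemic Diels–Alder adduct
Conditions: methyl acrylate (10 equiv), toluene, BHT (trace), 90 °C, sealed tube
Reagents that add atoms: none
Why: Thermal Diels–Alder reaction of the cyclohexa-2,4-dienone (diene termini C5 and C8), which forms C5–C6 and C7–C8 with the regiochemistry usual for these dienones (ester carbon on the terminus next to the carbonyl), places the ester endo, that is syn to the new C9=C10 alkene, and brings the dienophile in syn to the acetoxy group, so that C5, C7 and C8 are set relative to each other.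

Step 3
Reactants: 4 racemic Diels–Alder adduct
Product: 5 acetoxy keto ester (single antipode)
Conditions: preparative SFC on amylose tris(3,5-dimethylphenylcarbamate), CO2/MeOH, 35 °C
Reagents that add atoms: none
Why: Resolution of a racemate by chromatography on a chiral stationary phase, placed at the first rigid, configurationally stable bicycle, with the absolute configuration of the antipode that is kept to be confirmed by anomalous-dispersion X-ray analysis before it is carried on.

Step 4
Reactants: 5 acetoxy keto ester (single antipode)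
Product: 7 keto ester, via samarium enolate 6 (not isolated)
Conditions: SmI2 (2.5 equiv), THF/MeOH, −78 °C
Reagents that add atoms: none
Why: Reductive cleavage of an α-acyloxy ketone by SmI2 (ketyl, loss of acetate, second electron transfer), after which methanol protonates the trivalent samarium enolate 6 at C4 on its open face, the one turned to the C9=C10 bridge, so that the methyl group is left syn to the C6–C7 bridge.

Step 5
Reactants: 7 keto ester
Product: 8 vinyl carbinol ester
Conditions: CH2=CHMgBr (1.5 equiv), CeCl3 (1.5 equiv), THF, −78 °C; then H2O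
Reagents that add atoms: vinylmagnesium bromide, C=C[Mg]Br
Why: Organocerium-mediated Grignard 1,2-addition (little enolisation, ketone far faster than ester at −78 °C), in which the C3 carbonyl is attacked from the side of the C9=C10 bridge because the other face is closed by the C4 methyl group and the inward hydrogen on C7, so that the vinyl group ends syn to the alkene as the sigmatropic shift demands.

Step 6
Reactants: 8 vinyl carbinol ester
Product: 10 vinyl carbinol diol, via methyl ketone 9 (not isolated)
Conditions: MeLi (5 equiv), THF, −78 → 0 °C; then H2O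
Reagents that add atoms: methyllithium, [Li]C
Why: Double addition of methyllithium to the ester by way of methyl ketone 9 gives the dimethyl carbinol, which takes away the carbonyl that would make H7 acidic in the basic key step and serves as the masked isopropenyl group during the later osmylation.

Step 7
Reactants: 10 vinyl carbinol diol
Product: 14 cis-octalone, via dipotassium dialkoxide 11 (not isolated), via dipotassium enolate 12 (not isolated), via 4-epi octalone 13 (not isolated)
Conditions: KH (3 equiv), 18-crown-6 (3 equiv), THF, 0 °C → rt; then MeOH, rt → 40 °C; aq. NH4Cl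
Reagents that add atoms: none
Why: Anionic oxy-Cope rearrangement: the crown-ether-separated C3 alkoxide of 11 weakens the C3–C8 bond and the 1,5-diene C1=C2–C3–C8–C9=C10 undergoes a concerted [3,3] shift through the boat-shaped six-centre transition state that the bicycle imposes, forming C1–C10, breaking C3–C8 and leaving the C2=C3 enolate 12. The closest known reaction type is the KH/18-crown-6 rearrangement of 2-vinylbicyclo[2.2.2]oct-5-en-2-ols to cis-fused octalones. Ring A (C1–C2–C3–C4–C5–C10) closes as a six-membered carbocycle by the new sigmatropic σ bond C1–C10 (suprafacial on both allyl halves), and ring B (C5–C6–C7–C8=C9–C10) is the cyclohexene set free when the bridge bond breaks. The new stereocentre C10 is controlled by the bicyclic frame, since C1 can reach C10 only on the face turned to the C3–C4 bridge, so that H10 and the C5 methyl end cis and the bridgehead configuration set in step 2 and made single-handed in step 3 is relayed to the ring fusion. C4 becomes α to the C3 ketone on methanol quench, and the KOMe so formed equilibrates the first-formed 4α-epimer 13 to the 4β-methyl ketone 14, in which this methyl group is equatorial and cis to the C5 methyl instead of axial and syn to C9. The step needs the [3,3] path to win over fragmentation of the alkoxide, which is secured by the vinyl group lying syn to the C9=C10 bridge (step 5) and by the absence of an acidic hydrogen at C7 once the ester has become a carbinol (step 6).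

Step 8
Reactants: 14 cis-octalone
Product: 16 triol ketone, via osmate ester 15 (not isolated)
Conditions: OsO4 (1.05 equiv), TMEDA (1.1 equiv), CH2Cl2, −78 °C; then aq. Na2SO3, THF, 60 °C
Reagents that add atoms: osmium tetroxide, O=[Os](=O)(=O)=O
Why: Hydrogen-bond-directed syn-dihydroxylation, in which the OsO4·TMEDA complex is held by the homoallylic C11 hydroxyl on the β face, which is also the convex face of the cis-octalin since ring A lies under the α face, so that the cyclic ester 15 of hexavalent osmium and, after reductive cleavage, both hydroxyls are β, C8=C9 being the only alkene in the molecule.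

Step 9
Reactants: 16 triol ketone
Product: 17 acetonide ketone
Conditions: 2,2-dimethoxypropane, PPTS (cat.), acetone, rt
Reagents that add atoms: 2,2-dimethoxypropane, COC(C)(C)OC
Why: Acid-catalysed acetal exchange, in which only the cis-8,9-diol can close a five-membered dioxolane while the tertiary C11 hydroxyl and the ketone stay free.

Step 10
Reactants: 17 acetonide ketone
Product: 19 isopropenyl ketone, via sulfamate ester 18 (not isolated)
Conditions: Burgess reagent (2 equiv), toluene, rt → 60 °C
Reagents that add atoms: none
Why: Burgess dehydration, a syn elimination (Ei) of the tertiary sulfamate 18, in which the sulfamate oxygen is expected to sit anti to H7 so that neither methyl group has to face the axial 8β-oxygen, which leaves only methyl hydrogens within reach and should favour the isopropenyl over the isopropylidene alkene, and with C8 still an acetal carbon no conjugated enone can arise.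

Step 11
Reactants: 19 isopropenyl ketone
Product: 20 3α-alcohol
Conditions: Li (6 equiv), NH3(l)/THF, MeOH (4 equiv), −78 °C; then NH4Cl
Reagents that add atoms: none
Why: Dissolving-metal reduction, which gives the thermodynamically favoured alcohol: with the C5 methyl axial on ring A the new 3α-hydroxyl is equatorial and trans to the C4 methyl, whereas a hydride reagent would be kept off the axial path by the syn-axial C5 methyl and give mainly the axial 3β-epimer, and the isolated alkene and the acetal are inert.

Step 12
Reactants: 21 angelic acid, 22 (R)-pent-4-en-2-ol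
Product: 24 pentenyl angelate, via mixed anhydride 23 (not isolated)
Conditions: 2,4,6-trichlorobenzoyl chloride, Et3N, toluene, rt; then 22, 75 °C
Reagents that add atoms: none
Why: Esterification through the mixed 2,4,6-trichlorobenzoic anhydride 23 (Yamaguchi-type activation) without a nucleophilic catalyst, the established way to transfer an angeloyl group without Z to E isomerisation, and the carbinol stereocentre keeps its configuration because only its O–H bond reacts.

Step 13
Reactants: 24 pentenyl angelate, 25 acrylic acid
Product: 26 side-chain acid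
Conditions: second-generation Hoveyda–Grubbs catalyst RuCl2(H2IMes)(=CH-C6H4-2-OiPr) (5 mol %), acrylic acid (3 equiv), CH2Cl2, 40 °C
Reagents that add atoms: none
Why: Olefin cross-metathesis of the terminal alkene with acrylic acid, which gives the E-configured enoic acid under thermodynamic control as ethene escapes, the trisubstituted electron-poor angelate alkene being inert to the catalyst.

Step 14
Reactants: 20 3α-alcohol, 26 side-chain acid
Product: 27 acetonide ester
Conditions: DCC (1.5 equiv), DMAP (0.1 equiv), CH2Cl2, 0 °C → rt
Reagents that add atoms: none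
Why: Steglich esterification of the only hydroxyl left (equatorial, secondary), with catalytic DMAP at low temperature so that γ-deprotonation of the activated enoic acid (deconjugation or loss of the δ-acyloxy group) does not compete.

Step 15
Reactants: 27 acetonide ester
Product: 28 diol ester
Conditions: AcOH/H2O (4:1), 45 °C
Reagents that add atoms: none
Why: Acid hydrolysis of the dioxolane acetal under conditions mild enough for the two esters and the 1,1-disubstituted alkene.

Step 16
Reactants: 28 diol ester
Product: 29 9-O-triethylsilyl ether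
Conditions: Et3SiCl (1.1 equiv), imidazole, DMF, −20 → 0 °C
Reagents that add atoms: chlorotriethylsilane, CC[Si](Cl)(CC)CC
Why: Sterically controlled monosilylation of a diol: the 9β-hydroxyl is equatorial, whereas the 8β-hydroxyl is axial and flanked by the isopropenyl-bearing C7, so the silyl chloride should take O9 and leave free the hydroxyl that has to be oxidised.

Step 17
Reactants: 29 9-O-triethylsilyl ether
Product: 30 silyloxy ketone
Conditions: Dess–Martin periodinane (1.5 equiv), pyridine, CH2Cl2, 0 °C → rt
Reagents that add atoms: none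
Why: Dess–Martin oxidation of the one free secondary alcohol under buffered, non-basic conditions, so that neither the C7 stereocentre next to the new ketone nor the β,γ-position of the isopropenyl alkene is disturbed.

Step 18
Reactants: 30 silyloxy ketone
Product: 31 target CNP0210874.1
Conditions: HF·pyridine, THF/pyridine, 0 °C
Reagents that add atoms: none
Why: Fluoride-induced cleavage of the triethylsilyl ether in a buffered, weakly acidic medium that leaves the α-ketol, the β,γ-unsaturated ketone and both unsaturated esters as they are.

**Compound list**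

1 | 2,3-dimethylphenol | Cc1cccc(O)c1C | starting material
2 | (±)-6-acetoxy-5,6-dimethylcyclohexa-2,4-dien-1-one, racemate (both antipodes written) | CC(=O)O[C@]1(C)C(C)=CC=CC1=O.CC(=O)O[C@@]1(C)C(C)=CC=CC1=O | intermediate
3 | methyl acrylate | C=CC(=O)OC | starting material
4 | (±)-methyl 5-acetoxy-4,5-dimethyl-6-oxobicyclo[2.2.2]oct-7-ene-2-carboxylate, racemate (both antipodes written); in eremophilane numbering: bridgeheads C5 (methyl) and C8 (H), C3 ketone, C4 acetoxy syn to the C6–C7 bridge and C4 methyl syn to C9=C10, C7 ester syn to C9=C10 | O=C1[C@@](C)(OC(C)=O)[C@]2(C)C=C[C@H]1[C@@H](C(=O)OC)C2.O=C1[C@](C)(OC(C)=O)[C@@]2(C)C=C[C@@H]1[C@H](C(=O)OC)C2 | intermediate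
5 | acetoxy keto ester, the antipode of 4 with the C5, C7, C8 configuration of the target | O=C1[C@@](C)(OC(C)=O)[C@]2(C)C=C[C@H]1[C@@H](C(=O)OC)C2 | intermediate
6 | diiodosamarium C3=C4 enolate (trivalent samarium) of keto ester 7, formed in the flask | COC(=O)[C@H]1C[C@@]2(C)C=C[C@@H]1C(O[Sm](I)I)=C2C | intermediate
7 | keto ester: methyl 4,5-dimethyl-6-oxobicyclo[2.2.2]oct-7-ene-2-carboxylate with C4–H turned to C9=C10 (C4 methyl syn to the C6–C7 bridge) and the C7 ester syn to C9=C10 | O=C1[C@@H](C)[C@]2(C)C=C[C@H]1[C@@H](C(=O)OC)C2 | intermediate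
8 | vinyl carbinol ester: 7 with vinyl (syn to C9=C10) and hydroxyl (syn to the C6–C7 bridge) on C3 | C=C[C@]1(O)[C@@H](C)[C@]2(C)C=C[C@H]1[C@@H](C(=O)OC)C2 | intermediate
9 | methyl ketone: 8 with acetyl in place of the ester on C7, formed in the flask | C=C[C@]1(O)[C@@H](C)[C@]2(C)C=C[C@H]1[C@@H](C(C)=O)C2 | intermediate
10 | vinyl carbinol diol: 2-vinylbicyclo[2.2.2]oct-5-en-2-ol with bridgeheads C5 (methyl) and C8, C3 vinyl syn to C9=C10, C4 methyl syn to the C6–C7 bridge, C7 2-hydroxypropan-2-yl syn to C9=C10 | C=C[C@]1(O)[C@@H](C)[C@]2(C)C=C[C@H]1[C@@H](C(C)(C)O)C2 | intermediate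
11 | dipotassium dialkoxide of 10, formed in the flask | C=C[C@]1([O-])[C@@H](C)[C@]2(C)C=C[C@H]1[C@@H](C(C)(C)[O-])C2.[K+].[K+] | intermediate
12 | dipotassium C2=C3 enolate and C11 alkoxide of the 4α-methyl cis-octalone, formed in the flask | CC(C)([O-])[C@H]1C[C@@]2(C)[C@H](CC=C([O-])[C@H]2C)C=C1.[K+].[K+] | intermediate
13 | 4-epi octalone: 14 with the C4 methyl α, formed in the flask | CC(C)(O)[C@H]1C[C@@]2(C)[C@H](CCC(=O)[C@H]2C)C=C1 | intermediate
14 | cis-octalone: 3-oxo, C8=C9, 4β-methyl, 5β-methyl, 10β-H, 7β-(2-hydroxypropan-2-yl) | CC(C)(O)[C@H]1C[C@@]2(C)[C@H](CCC(=O)[C@@H]2C)C=C1 | intermediate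
15 | cyclic 8β,9β-osmate ester (hexavalent osmium) of 14 as its TMEDA complex, formed in the flask | CC(C)(O)[C@H]1C[C@@]2(C)[C@H](CCC(=O)[C@@H]2C)[C@H]3O[Os](=O)(=O)O[C@@H]13.CN(C)CCN(C)C | intermediate
16 | triol ketone: 3-oxo, 8β-OH, 9β-OH, 4β,5β-dimethyl, 10β-H, 7β-(2-hydroxypropan-2-yl) | CC(C)(O)[C@H]1C[C@@]2(C)[C@H](CCC(=O)[C@@H]2C)[C@@H](O)[C@H]1O | intermediate
17 | acetonide ketone: 8β,9β-O-isopropylidene derivative of 16 | CC(C)(O)[C@H]1C[C@@]2(C)[C@H](CCC(=O)[C@@H]2C)[C@H]3OC(C)(C)O[C@@H]13 | intermediate
18 | C11 N-(methoxycarbonyl)sulfamate ester of 17, triethylammonium salt, formed in the flask | COC(=O)[N-]S(=O)(=O)OC(C)(C)[C@H]1C[C@@]2(C)[C@H](CCC(=O)[C@@H]2C)[C@H]3OC(C)(C)O[C@@H]13.CC[NH+](CC)CC | intermediate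
19 | isopropenyl ketone: 3-oxo, 7β-isopropenyl, 8β,9β-O-isopropylidene, 4β,5β-dimethyl, 10β-H | C=C(C)[C@H]1C[C@@]2(C)[C@H](CCC(=O)[C@@H]2C)[C@H]3OC(C)(C)O[C@@H]13 | intermediate
20 | 3α-alcohol: 19 with an equatorial 3α-hydroxyl in place of the ketone | C=C(C)[C@H]1C[C@@]2(C)[C@H](CC[C@@H](O)[C@@H]2C)[C@H]3OC(C)(C)O[C@@H]13 | intermediate
21 | angelic acid, (Z)-2-methylbut-2-enoic acid | C/C=C(/C)C(=O)O | starting material
22 | (R)-pent-4-en-2-ol | C=CC[C@@H](C)O | starting material
23 | angelic 2,4,6-trichlorobenzoic anhydride, formed in the flask | C/C=C(/C)C(=O)OC(=O)c1c(Cl)cc(Cl)cc1Cl | intermediate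
24 | pentenyl angelate: (R)-pent-4-en-2-yl (Z)-2-methylbut-2-enoate | C=CC[C@@H](C)OC(=O)/C(C)=C\C | intermediate
25 | acrylic acid | C=CC(=O)O | starting material
26 | side-chain acid: (2E,5R)-5-{[(2Z)-2-methylbut-2-enoyl]oxy}hex-2-enoic acid | OC(=O)/C=C/C[C@@H](C)OC(=O)/C(C)=C\C | intermediate
27 | acetonide ester: 3α-ester of 20 with acid 26 | C=C(C)[C@H]1C[C@@]2(C)[C@H](CC[C@@H](OC(=O)/C=C/C[C@@H](C)OC(=O)/C(C)=C\C)[C@@H]2C)[C@H]3OC(C)(C)O[C@@H]13 | intermediate
28 | diol ester: 27 without the acetonide (8β-OH, 9β-OH) | C=C(C)[C@H]1C[C@@]2(C)[C@H](CC[C@@H](OC(=O)/C=C/C[C@@H](C)OC(=O)/C(C)=C\C)[C@@H]2C)[C@@H](O)[C@H]1O | intermediate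
29 | 9-O-triethylsilyl ether of 28 (8β-OH free) | C=C(C)[C@H]1C[C@@]2(C)[C@H](CC[C@@H](OC(=O)/C=C/C[C@@H](C)OC(=O)/C(C)=C\C)[C@@H]2C)[C@@H](O[Si](CC)(CC)CC)[C@H]1O | intermediate
30 | silyloxy ketone: 8-oxo, 9β-triethylsilyloxy | C=C(C)[C@H]1C[C@@]2(C)[C@H](CC[C@@H](OC(=O)/C=C/C[C@@H](C)OC(=O)/C(C)=C\C)[C@@H]2C)[C@@H](O[Si](CC)(CC)CC)C1=O | intermediate
31 | CNP0210874.1: (1R,3R,4aR,5R,6R,8aS)-1-hydroxy-4a,5-dimethyl-2-oxo-3-(prop-1-en-2-yl)decahydronaphthalen-6-yl (2E,5R)-5-{[(2Z)-2-methylbut-2-enoyl]oxy}hex-2-enoate | C=C(C)[C@H]1C[C@@]2(C)[C@H](CC[C@@H](OC(=O)/C=C/C[C@@H](C)OC(=O)/C(C)=C\C)[C@@H]2C)[C@@H](O)C1=O | target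

**Count and risks**

Total: 18 steps. Longest linear sequence: 16 steps (steps 1–11 and 14–18) from 2,3-dimethylphenol; the side-chain acid takes 2 steps (12–13).

The three steps most likely to fail, in falling order of risk:

Step 16. The silyl chloride may not tell the equatorial O9 from the axial O8 well enough, or the silyl group may wander between the two oxygens, so that the wrong hydroxyl is left for oxidation. The fallback sets out from 28 and comes back at 31. The diol is heated with Bu2SnO in toluene with removal of water to give the dibutylstannylene acetal F1, whose equatorial oxygen is the one alkylated by 4-methoxybenzyl chloride/Bu4NI to give the 9-O-(4-methoxybenzyl) ether F2. Dess–Martin oxidation of the free 8β-hydroxyl then gives the 4-methoxybenzyloxy ketone F3, and DDQ in wet CH2Cl2 removes the benzyl group to give 31.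

Step 7. Once the shift has made the free C11 alkoxide homoallylic to C8=C9 it may open a retro-allylation path with loss of acetone, or the dialkoxide may aggregate and react sluggishly so that cleavage of the C3 alkoxide competes with the shift. The fallback sets out from 10 and comes back at 14. The less hindered C11 hydroxyl is silylated alone (Et3SiOTf, 2,6-lutidine, CH2Cl2, −78 °C) to give the C11 triethylsilyl ether F4. KH/18-crown-6 converts it into the potassium alkoxide F5, which rearranges to the potassium enolate F6. Methanol quench gives the 4-epi ketone F7, and equilibration by the KOMe formed gives the silylated cis-octalone F8, from which Bu4NF in THF sets 14 free.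

Step 14. While the hindered alcohol reacts slowly, the activated acid may lose its δ-acyloxy group by γ-deprotonation and elimination, or may deconjugate. The fallback sets out from 20 and comes back at 27. The alcohol is acylated with acryloyl chloride/iPr2NEt to give the 3α-acrylate F9, and the side chain is completed by cross-metathesis of F9 with pentenyl angelate 24 under the conditions of step 13, in which the 1,1-disubstituted isopropenyl alkene should be far slower than the acrylate.

Further compounds
F1 | step 16 | dibutylstannylene acetal of diol ester 28 | C=C(C)[C@H]1C[C@@]2(C)[C@H](CC[C@@H](OC(=O)/C=C/C[C@@H](C)OC(=O)/C(C)=C\C)[C@@H]2C)[C@H]3O[Sn](CCCC)(CCCC)O[C@@H]13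
F2 | step 16 | 9-O-(4-methoxybenzyl) ether of diol ester 28 | C=C(C)[C@H]1C[C@@]2(C)[C@H](CC[C@@H](OC(=O)/C=C/C[C@@H](C)OC(=O)/C(C)=C\C)[C@@H]2C)[C@@H](OCc3ccc(OC)cc3)[C@H]1O
F3 | step 16 | 4-methoxybenzyloxy ketone (8-oxo, 9β-O-(4-methoxybenzyl)) | C=C(C)[C@H]1C[C@@]2(C)[C@H](CC[C@@H](OC(=O)/C=C/C[C@@H](C)OC(=O)/C(C)=C\C)[C@@H]2C)[C@@H](OCc3ccc(OC)cc3)C1=O
F4 | step 7 | C11 triethylsilyl ether of vinyl carbinol diol 10 | C=C[C@]1(O)[C@@H](C)[C@]2(C)C=C[C@H]1[C@@H](C(C)(C)O[Si](CC)(CC)CC)C2
F5 | step 7 | potassium C3 alkoxide of F4 | C=C[C@]1([O-])[C@@H](C)[C@]2(C)C=C[C@H]1[C@@H](C(C)(C)O[Si](CC)(CC)CC)C2.[K+]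
F6 | step 7 | potassium C2=C3 enolate of the 4α-methyl cis-octalone C11 triethylsilyl ether | CC[Si](CC)(CC)OC(C)(C)[C@H]1C[C@@]2(C)[C@H](CC=C([O-])[C@H]2C)C=C1.[K+]
F7 | step 7 | 4-epi ketone (4α-methyl) C11 triethylsilyl ether | CC[Si](CC)(CC)OC(C)(C)[C@H]1C[C@@]2(C)[C@H](CCC(=O)[C@H]2C)C=C1
F8 | step 7 | C11 triethylsilyl ether of cis-octalone 14 | CC[Si](CC)(CC)OC(C)(C)[C@H]1C[C@@]2(C)[C@H](CCC(=O)[C@@H]2C)C=C1
F9 | step 14 | 3α-acrylate of alcohol 20 | C=C(C)[C@H]1C[C@@]2(C)[C@H](CC[C@@H](OC(=O)C=C)[C@@H]2C)[C@H]3OC(C)(C)O[C@@H]13
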